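**Retrosynthetic overview**

1. Numbering: C1 = CO2H, C2 = CH2, ring O1–O2–C3–C4–C5–C6 (O2 on C3, O1 on C6), chain C7=C8(Et)–C9–C10(Et)–C11=C12–C13–C14; the target is (3S,4S,6S,7E,10R,11E). Feature used: in the 1,2-dioxane, C3 and C6 are linked twice (through O1–O2 and through C4–C5) and each carries one exocyclic carbon (C2, C7); a C2–C7 bond would close the carbocycle C2–C3–C4–C5–C6–C7, which with the ethyl groups on C4 and C6 is the ring of 1,3-diethylbenzene, the dioxane being its C3/C6 endoperoxide.
2. Disconnections, last bond first: CO2H ⇐ C1 aldehyde ⇐ enol ether (one-carbon Wittig at C2); C11=C12 (Julia–Kocienski); C9–C10 (Evans alkylation, sets C10); C7=C8 (Horner–Wadsworth–Emmons, sets 7E); C2/C7 dialdehyde ⇐ glycol cleavage of a bicyclic cis-diol; C4–H ⇐ diimide on C4=C5.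
3. Ring order: the carbocycle is bought as the arene and made chiral by enzymatic cis-dihydroxylation (C2, C7); the 1,2-dioxane, the only ring of the target, is closed next by [4+2] addition of singlet oxygen to the diene acetonide (sets C3, C6); the carbocycle is then cut at C2–C7.

Key step: step 3

Assumption: toluene dioxygenase is taken to oxidise 1,3-diethylbenzene at the ring bond next to one ethyl group with the facial sense it shows for toluene, ethylbenzene and m-xylene.

Abbreviation: Dx = (3R,4S,6S)-4,6-diethyl-3-(2-methoxyethenyl)-1,2-dioxan-6-yl, the ring made in step 7, attached through C6. Its C3 descriptor is R only because the vinyl ether outranks C4; the geometry is that of the target. The enol ether is an E/Z mixture throughout and its SMILES bond is left undefined.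

**Route**

Step 1
Reactants: 1 1,3-diethylbenzene; 2 dioxygen (air)
Product: 3 (1S,2R)-3,5-diethylcyclohexa-3,5-diene-1,2-diol
Conditions: whole cells of E. coli JM109(pDTG601) expressing toluene dioxygenase, glucose, phosphate buffer pH 7.2, air, 30 °C; EtOAc extraction at pH 8
Reagents that add atoms: none
Why: Enzymatic arene cis-dihydroxylation adds both atoms of O2 to one face of the only unsubstituted ring bond flanking an ethyl group, so the two carbinol centres (future C2 and C7) are set by the enzyme with the sense known for monoalkylbenzenes.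

Step 2
Reactants: 3 (1S,2R)-3,5-diethylcyclohexa-3,5-diene-1,2-diol; 4 2,2-dimethoxypropane
Product: 5 (3aR,7aS)-4,6-diethyl-2,2-dimethyl-3a,7a-dihydro-1,3-benzodioxole (acetonide of 3)
Conditions: 4 (excess), p-TsOH·H2O (cat.), acetone, 0 °C; Et3N quench
Reagents that add atoms: none
Why: Acid-catalysed transketalisation of the cis-diol gives the cis-fused dioxolane, which stops dehydration to the phenol and covers one face of the diene without touching a stereocentre.

Step 3
Reactants: 5 acetonide of 3; 2 dioxygen (as photogenerated singlet oxygen)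
Product: 6 1,5-diethyl-7,8-(isopropylidenedioxy)-2,3-dioxabicyclo[2.2.2]oct-5-ene with the dioxolane anti to the O–O bridge (bridgeheads = target C6 with ethyl and C3 with H)
Conditions: O2, 5,10,15,20-tetraphenylporphyrin (cat.), CH2Cl2, visible light, −30 °C; kept cold and used at once
Reagents that add atoms: none
Why: Sensitised energy transfer gives singlet oxygen, which adds to the ring-locked s-cis diene C3=C4–C5=C6 in a concerted suprafacial [4+2] cycloaddition that forms C3–O2 and C6–O1 together. The closest known reaction is the photooxygenation of acetonides of microbial arene cis-dihydrodiols, and of α-terpinene to ascaridole. The 1,2-dioxane ring O1–O2–C3–C4–C5–C6 is closed by this cycloaddition, not by a stepwise ring closure, and appears as the peroxide ring of a 2,3-dioxabicyclo[2.2.2]oct-5-ene. C3 and C6 are set together by approach of oxygen to the diene face opposite the dioxolane, so both are dictated by the enzyme-set carbons C2 and C7 and end up cis-bridged to them. The step needs facial selectivity and [4+2] over ene periselectivity; the cis-fused acetonide secures the first, and the cisoid cyclic diene, which reacts faster at low temperature than the allylic C–H bonds of the ethyl groups, secures the second.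

Step 4
Reactants: 6 unsaturated endoperoxide acetonide
Product: 7 1,5-diethyl-7,8-(isopropylidenedioxy)-2,3-dioxabicyclo[2.2.2]octane with the C5 ethyl group on the side of the C7–C8 bridge
Conditions: KO2CN=NCO2K (excess, in portions), AcOH, CH2Cl2, −78 °C → rt
Reagents that add atoms: none
Why: Diimide reduction (concerted syn transfer of two hydrogens) saturates the strained bridge alkene without touching the O–O bond, and hydrogen arrives on the face flanked by the bare peroxide bridge because the other face is covered by the dioxolane, which places the C4 ethyl group cis to C2 and C7 as in the target.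

Step 5
Reactants: 7 saturated endoperoxide acetonide
Product: 8 1,5-diethyl-2,3-dioxabicyclo[2.2.2]octane-7,8-diol (cis-diol anti to O–O, C5 ethyl as in 7)
Conditions: CF3CO2H/H2O (4:1), 0 °C → rt
Reagents that add atoms: none
Why: Acid-catalysed acetal hydrolysis frees the cis-diol, and the dialkyl peroxide, whose tertiary C–O bond sits at a bridgehead and cannot ionise easily, tolerates aqueous acid.

Step 6
Reactants: 8 endoperoxide diol
Product: 9 (3R,4S,6S)-4,6-diethyl-1,2-dioxane-3,6-dicarbaldehyde (both formyl groups and the C4 ethyl on one face)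
Conditions: NaIO4 on SiO2, CH2Cl2, rt; filtered and used crude
Reagents that add atoms: none
Why: Periodate glycol cleavage (Malaprade reaction) of the rigid cis-diol through a cyclic periodate ester cuts the C2–C7 bond and releases the monocyclic dioxane with C2 and C7 as cis formyl groups, in a neutral medium that spares the base-sensitive C3–H.

Step 7
Reactants: 9 dialdehyde; 10 (methoxymethyl)triphenylphosphonium chloride
Product: 12 (3R,4S,6S)-4,6-diethyl-3-(2-methoxyethenyl)-1,2-dioxane-6-carbaldehyde (Dx–CHO), via (methoxymethylene)triphenylphosphorane 11 (not isolated)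
Conditions: 10 (1.05 equiv), KN(SiMe3)2, THF, −78 → 0 °C; ylide added slowly to 9, THF, −78 °C
Reagents that add atoms: none
Why: Wittig methoxymethylenation with one equivalent of the bulky ylide should take the formyl group on the secondary carbon C3 and leave the neopentyl-type formyl group on quaternary C6, fast carbonyl addition at −78 °C outrunning deprotonation at C3, and the enol ether carries the new carbon C1.

Step 8
Reactants: 12 Dx–CHO; 13 triethyl 2-phosphonobutanoate
Product: 15 ethyl (E)-2-ethyl-3-Dx-prop-2-enoate, via sodium phosphonate carbanion 14 (not isolated)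
Conditions: 13, NaH, THF, 0 °C; then 12, 0 °C → rt
Reagents that add atoms: none
Why: Horner–Wadsworth–Emmons olefination of the aldehyde, which has no α-hydrogen, with the α-ethyl phosphonate anion gives the trisubstituted enoate with the ester trans to the bulky dioxane carbon, which is the 7E geometry with the ester carbon as the future C9.

Step 9
Reactants: 15 (E)-enoate
Product: 16 (E)-2-ethyl-3-Dx-prop-2-en-1-ol
Conditions: i-Bu2AlH (2.5 equiv), CH2Cl2, −78 °C; aq. KNaC4H4O6 work-up
Reagents that add atoms: none
Why: Hydride 1,2-reduction of the conjugated ester with i-Bu2AlH gives the allylic alcohol, and dialkyl peroxides and enol ethers are inert to this reagent at −78 °C.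

Step 10
Reactants: 16 allylic alcohol
Product: 18 (E)-1-bromo-2-ethyl-3-Dx-prop-2-ene, via allylic mesylate 17 (not isolated)
Conditions: MsCl, Et3N, THF, −40 °C; then LiBr, 0 °C
Reagents that add atoms: methanesulfonyl chloride, CS(=O)(=O)Cl (kept only in 17); lithium bromide, [Li+].[Br-]
Why: Mesylation and in situ SN2 displacement by bromide give the primary allylic bromide without a phosphine, which could attack the peroxide, and without allylic transposition because the γ-carbon is shielded by the quaternary centre.

Step 11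
Reactants: 19 (S)-4-benzyloxazolidin-2-one; 20 butanoyl chloride
Product: 21 (S)-4-benzyl-3-butanoyloxazolidin-2-one
Conditions: Et3N, 4-(dimethylamino)pyridine (cat.), CH2Cl2, 0 °C → rt
Reagents that add atoms: none
Why: N-Acylation of the oxazolidinone by the acid chloride under nucleophilic catalysis is the standard entry to the Evans imide.

Step 12
Reactants: 18 allylic bromide; 21 (S)-4-benzyl-3-butanoyloxazolidin-2-one
Product: 23 (S)-4-benzyl-3-[(2R,4E)-2,4-diethyl-5-Dx-pent-4-enoyl]oxazolidin-2-one, via sodium Z-enolate of the butanoyl imide 22 (not isolated)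
Conditions: 21 (2 equiv), NaN(SiMe3)2, THF, −78 °C; then 18, −78 → −40 °C
Reagents that add atoms: none
Why: In this Evans asymmetric alkylation the chelated sodium Z-enolate is attacked by the reactive allylic bromide on the face opposite the benzyl group, which sets C10 as R, while the hindered dialkyl peroxide is not attacked by the stabilised enolate at low temperature.

Step 13
Reactants: 23 alkylated imide
Product: 24 (2R,4E)-2,4-diethyl-5-Dx-pent-4-en-1-ol
Conditions: LiBH4, H2O (1 equiv), Et2O, 0 °C
Reagents that add atoms: none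
Why: Reductive cleavage of the imide with LiBH4 gives the primary alcohol and returns the auxiliary, a borohydride reduction that leaves 1,2-dioxanes intact and does not epimerise C10.

Step 14
Reactants: 24 primary alcohol
Product: 25 (2R,4E)-2,4-diethyl-5-Dx-pent-4-enal
Conditions: Dess–Martin periodinane, NaHCO3, CH2Cl2, 0 °C → rt
Reagents that add atoms: none
Why: Dess–Martin oxidation under bicarbonate buffer gives the α-branched aldehyde without epimerisation at C10 and without acid damage to the enol ether.

Step 15
Reactants: 26 1-phenyl-1H-tetrazole-5-thiol; 27 1-bromopropane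
Product: 28 1-phenyl-5-(propylsulfanyl)-1H-tetrazole
Conditions: K2CO3, acetone, reflux
Reagents that add atoms: none
Why: S-Alkylation of the acidic tetrazole thiol by SN2 reaction with a primary bromide.

Step 16
Reactants: 28 sulfide
Product: 29 1-phenyl-5-(propylsulfonyl)-1H-tetrazole
Conditions: 30% aq. H2O2, (NH4)6Mo7O24·4H2O (cat.), EtOH, 0 °C → rt
Reagents that add atoms: hydrogen peroxide, OO
Why: Molybdate-catalysed sulfide oxidation with hydrogen peroxide gives the sulfone needed for the Julia–Kocienski reaction.

Step 17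
Reactants: 25 aldehyde; 29 1-phenyl-5-(propylsulfonyl)-1H-tetrazole
Product: 31 (3R,4S,6S)-4,6-diethyl-6-[(1E,4R,5E)-2,4-diethylocta-1,5-dien-1-yl]-3-(2-methoxyethenyl)-1,2-dioxane, via potassium sulfonyl carbanion 30 (not isolated)
Conditions: 29, KN(SiMe3)2, DME, −60 °C; then 25, −60 °C → rt
Reagents that add atoms: none
Why: Julia–Kocienski olefination of the α-branched aldehyde with the premetallated phenyltetrazolyl sulfone gives the 11E alkene through anti addition, Smiles rearrangement and elimination, and the low temperature keeps C10 from epimerising.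

Step 18
Reactants: 31 enol ether
Product: 32 2-[(3S,4S,6S)-4,6-diethyl-6-[(1E,4R,5E)-2,4-diethylocta-1,5-dien-1-yl]-1,2-dioxan-3-yl]acetaldehyde
Conditions: 1 M aq. HCl, THF, 0 °C → rt; used crude
Reagents that add atoms: water, O
Why: Acid-catalysed enol ether hydrolysis (C-protonation, hydration of the oxocarbenium ion, loss of methanol) unmasks the C1 aldehyde under conditions too mild to ionise the allylic C6–O bond.

Step 19
Reactants: 32 aldehyde
Product: 33 2-[(3S,4S,6S)-4,6-diethyl-6-[(1E,4R,5E)-2,4-diethylocta-1,5-dien-1-yl]-1,2-dioxan-3-yl]acetic acid (target)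
Conditions: NaClO2, NaH2PO4, 2-methylbut-2-ene, t-BuOH/H2O, 0 °C → rt
Reagents that add atoms: sodium chlorite, [Na+].[O-]Cl=O
Why: Pinnick oxidation in buffered, weakly acidic medium with an alkene scavenger turns the aldehyde into the acid without touching the two alkenes, the peroxide or the β-peroxy position, which eliminates only under base.

**Compound list**

1 | 1,3-diethylbenzene | CCc1cccc(CC)c1 | starting material
2 | dioxygen | O=O | starting material
3 | (1S,2R)-3,5-diethylcyclohexa-3,5-diene-1,2-diol | O[C@H]1C=C(CC)C=C(CC)[C@H]1O | intermediate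
4 | 2,2-dimethoxypropane | COC(C)(C)OC | starting material
5 | (3aR,7aS)-4,6-diethyl-2,2-dimethyl-3a,7a-dihydro-1,3-benzodioxole | CC1(C)O[C@H]2C=C(CC)C=C(CC)[C@H]2O1 | intermediate
6 | 1,5-diethyl-7,8-(isopropylidenedioxy)-2,3-dioxabicyclo[2.2.2]oct-5-ene, dioxolane anti to O–O | CC[C@@]12C=C(CC)[C@@H](OO1)[C@@H]1OC(C)(C)O[C@H]21 | intermediate
7 | 1,5-diethyl-7,8-(isopropylidenedioxy)-2,3-dioxabicyclo[2.2.2]octane, C5 ethyl toward the C7–C8 bridge | CC[C@@]12C[C@H](CC)[C@@H](OO1)[C@@H]1OC(C)(C)O[C@H]21 | intermediate
8 | 1,5-diethyl-2,3-dioxabicyclo[2.2.2]octane-7,8-diol, cis-diol anti to O–O | CC[C@@]12C[C@H](CC)[C@@H](OO1)[C@H](O)[C@@H]2O | intermediate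
9 | (3R,4S,6S)-4,6-diethyl-1,2-dioxane-3,6-dicarbaldehyde | O=C[C@]1(CC)C[C@H](CC)[C@H](C=O)OO1 | intermediate
10 | (methoxymethyl)triphenylphosphonium chloride | [Cl-].COC[P+](c1ccccc1)(c1ccccc1)c1ccccc1 | starting material
11 | (methoxymethylene)triphenylphosphorane | COC=P(c1ccccc1)(c1ccccc1)c1ccccc1 | intermediate (not isolated)
12 | (3R,4S,6S)-4,6-diethyl-3-(2-methoxyethenyl)-1,2-dioxane-6-carbaldehyde (Dx–CHO) | O=C[C@]1(CC)C[C@H](CC)[C@H](C=COC)OO1 | intermediate
13 | triethyl 2-phosphonobutanoate | CCOC(=O)C(CC)P(=O)(OCC)OCC | starting material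
14 | sodium salt of the carbanion of 13 | [Na+].CCOC(=O)[C-](CC)P(=O)(OCC)OCC | intermediate (not isolated)
15 | ethyl (E)-2-ethyl-3-Dx-prop-2-enoate | CCOC(=O)/C(CC)=C/[C@]1(CC)C[C@H](CC)[C@H](C=COC)OO1 | intermediate
16 | (E)-2-ethyl-3-Dx-prop-2-en-1-ol | OC/C(CC)=C/[C@]1(CC)C[C@H](CC)[C@H](C=COC)OO1 | intermediate
17 | (E)-2-ethyl-3-Dx-prop-2-en-1-yl methanesulfonate | CS(=O)(=O)OC/C(CC)=C/[C@]1(CC)C[C@H](CC)[C@H](C=COC)OO1 | intermediate (not isolated)
18 | (E)-1-bromo-2-ethyl-3-Dx-prop-2-ene | BrC/C(CC)=C/[C@]1(CC)C[C@H](CC)[C@H](C=COC)OO1 | intermediate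
19 | (S)-4-benzyloxazolidin-2-one | O=C1N[C@@H](Cc2ccccc2)CO1 | starting material
20 | butanoyl chloride | CCCC(Cl)=O | starting material
21 | (S)-4-benzyl-3-butanoyloxazolidin-2-one | CCCC(=O)N1[C@@H](Cc2ccccc2)COC1=O | intermediate
22 | sodium Z-enolate of 21 | [Na+].CC/C=C(\[O-])N1[C@@H](Cc2ccccc2)COC1=O | intermediate (not isolated)
23 | (S)-4-benzyl-3-[(2R,4E)-2,4-diethyl-5-Dx-pent-4-enoyl]oxazolidin-2-one | CC[C@H](C/C(CC)=C/[C@]1(CC)C[C@H](CC)[C@H](C=COC)OO1)C(=O)N1[C@@H](Cc2ccccc2)COC1=O | intermediate
24 | (2R,4E)-2,4-diethyl-5-Dx-pent-4-en-1-ol | CC[C@@H](CO)C/C(CC)=C/[C@]1(CC)C[C@H](CC)[C@H](C=COC)OO1 | intermediate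
25 | (2R,4E)-2,4-diethyl-5-Dx-pent-4-enal | CC[C@@H](C=O)C/C(CC)=C/[C@]1(CC)C[C@H](CC)[C@H](C=COC)OO1 | intermediate
26 | 1-phenyl-1H-tetrazole-5-thiol | Sc1nnnn1-c1ccccc1 | starting material
27 | 1-bromopropane | CCCBr | starting material
28 | 1-phenyl-5-(propylsulfanyl)-1H-tetrazole | CCCSc1nnnn1-c1ccccc1 | intermediate
29 | 1-phenyl-5-(propylsulfonyl)-1H-tetrazole | CCCS(=O)(=O)c1nnnn1-c1ccccc1 | intermediate
30 | potassium salt of the α-sulfonyl carbanion of 29 | [K+].CC[CH-]S(=O)(=O)c1nnnn1-c1ccccc1 | intermediate (not isolated)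
31 | (3R,4S,6S)-4,6-diethyl-6-[(1E,4R,5E)-2,4-diethylocta-1,5-dien-1-yl]-3-(2-methoxyethenyl)-1,2-dioxane | CC/C=C/[C@H](CC)C/C(=C/[C@]1(CC)C[C@H](CC)[C@H](C=COC)OO1)CC | intermediate
32 | 2-[(3S,4S,6S)-4,6-diethyl-6-[(1E,4R,5E)-2,4-diethylocta-1,5-dien-1-yl]-1,2-dioxan-3-yl]acetaldehyde | CC/C=C/[C@H](CC)C/C(=C/[C@]1(CC)C[C@H](CC)[C@H](CC=O)OO1)CC | intermediate
33 | 2-[(3S,4S,6S)-4,6-diethyl-6-[(1E,4R,5E)-2,4-diethylocta-1,5-dien-1-yl]-1,2-dioxan-3-yl]acetic acid | CC/C=C/[C@H](CC)C/C(=C/[C@]1(CC)C[C@H](CC)[C@H](CC(=O)O)OO1)CC | target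

**Step count**

Total step count: 19. Longest linear sequence: 16 steps (1–10, 12–14, 17–19); steps 11, 15 and 16 make the two side-chain reagents.

**Steps most likely to fail**

1. Step 1. The dioxygenase may turn over the meta-dialkyl arene slowly, or divert oxidation to a benzylic C–H bond of an ethyl group, so that little ring diol accumulates. The fallback sets out from dioxygen 2 and, in place of 1, from commercial 1,3-dibromobenzene F1, which has no benzylic hydrogen and belongs to the dihalobenzenes that the same whole cells dihydroxylate. This should give (1S,2S)-3,5-dibromocyclohexa-3,5-diene-1,2-diol F2, which with 4 and p-TsOH gives the acetonide (3aS,7aS)-4,6-dibromo-2,2-dimethyl-3a,7a-dihydro-1,3-benzodioxole F3. A twofold Negishi coupling of F3 with Et2Zn under PdCl2(dppf) catalysis (dppf = 1,1′-bis(diphenylphosphino)ferrocene) in THF replaces both vinylic bromides by ethyl groups and comes back to the route at 5.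

2. Step 7. The ylide may fail to tell the two formyl groups apart (double olefination or attack at the C6 formyl group), and as a base it may trigger O–O fragmentation through the acidic C3–H. The fallback sets out from dialdehyde 9. NaBH4 in MeOH at −40 °C reduces both formyl groups to [4,6-diethyl-1,2-dioxane-3,6-diyl]dimethanol F4. t-BuPh2SiCl and imidazole at −20 °C silylate the hydroxymethyl group on the secondary carbon C3 and leave the neopentyl one, giving the mono(tert-butyldiphenylsilyl) ether F5; mis-silylated material can be recycled with Bu4NF. Dess–Martin oxidation gives the C6 aldehyde F6, and the Horner–Wadsworth–Emmons reaction of step 8 gives the silyloxymethyl enoate F7. Bu4NF buffered with AcOH frees the hydroxymethyl enoate F8, and Dess–Martin oxidation gives the formyl enoate F9. The Wittig reaction with ylide 11 at −78 °C, now with a single formyl group in the molecule, gives 15, where the route is rejoined.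

3. Step 4. Hydrogen transfer may not discriminate cleanly between the two faces of the trisubstituted bridge alkene, because the acetonide methyl groups are tied back, which would give the C4 epimer. The fallback sets out from diol 3. t-BuMe2SiOTf and 2,6-lutidine at −78 °C give the bis(tert-butyldimethylsilyl) ether of 3 F10, whose two bulky silyloxy groups end up directly over one face of the future bridge alkene. Photooxygenation as in step 3 gives the bis(silyloxy) endoperoxide F11, and diimide reduction as in step 4 gives the saturated bis(silyloxy) endoperoxide F12. Bu4NF then removes both silyl groups and gives diol 8, where the route is rejoined; the acid step 5 is not needed.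

**Further compounds**

F1 | step 1 | 1,3-dibromobenzene | Brc1cccc(Br)c1
F2 | step 1 | (1S,2S)-3,5-dibromocyclohexa-3,5-diene-1,2-diol | O[C@H]1C=C(Br)C=C(Br)[C@H]1O
F3 | step 1 | (3aS,7aS)-4,6-dibromo-2,2-dimethyl-3a,7a-dihydro-1,3-benzodioxole | CC1(C)O[C@H]2C=C(Br)C=C(Br)[C@H]2O1
F4 | step 7 | [4,6-diethyl-1,2-dioxane-3,6-diyl]dimethanol, ring configuration of 9 | OC[C@]1(CC)C[C@H](CC)[C@H](CO)OO1
F5 | step 7 | mono(tert-butyldiphenylsilyl) ether of F4 at the C3 hydroxymethyl group | OC[C@]1(CC)C[C@H](CC)[C@H](CO[Si](c2ccccc2)(c2ccccc2)C(C)(C)C)OO1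
F6 | step 7 | 3-[(tert-butyldiphenylsilyloxy)methyl]-4,6-diethyl-1,2-dioxane-6-carbaldehyde | O=C[C@]1(CC)C[C@H](CC)[C@H](CO[Si](c2ccccc2)(c2ccccc2)C(C)(C)C)OO1
F7 | step 7 | ethyl (E)-2-ethyl-3-[3-(silyloxymethyl)dioxanyl]prop-2-enoate, silyl = tert-butyldiphenylsilyl | CCOC(=O)/C(CC)=C/[C@]1(CC)C[C@H](CC)[C@H](CO[Si](c2ccccc2)(c2ccccc2)C(C)(C)C)OO1
F8 | step 7 | ethyl (E)-2-ethyl-3-[3-(hydroxymethyl)dioxanyl]prop-2-enoate | CCOC(=O)/C(CC)=C/[C@]1(CC)C[C@H](CC)[C@H](CO)OO1
F9 | step 7 | ethyl (E)-2-ethyl-3-(3-formyldioxanyl)prop-2-enoate | CCOC(=O)/C(CC)=C/[C@]1(CC)C[C@H](CC)[C@H](C=O)OO1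
F10 | step 4 | bis(tert-butyldimethylsilyl) ether of 3 | CC(C)(C)[Si](C)(C)O[C@H]1C=C(CC)C=C(CC)[C@H]1O[Si](C)(C)C(C)(C)C
F11 | step 4 | 1,5-diethyl-7,8-bis(tert-butyldimethylsilyloxy)-2,3-dioxabicyclo[2.2.2]oct-5-ene, silyloxy groups anti to O–O | CC[C@@]12C=C(CC)[C@@H](OO1)[C@H](O[Si](C)(C)C(C)(C)C)[C@@H]2O[Si](C)(C)C(C)(C)C
F12 | step 4 | 1,5-diethyl-7,8-bis(tert-butyldimethylsilyloxy)-2,3-dioxabicyclo[2.2.2]octane, C5 ethyl toward the C7–C8 bridge | CC[C@@]12C[C@H](CC)[C@@H](OO1)[C@H](O[Si](C)(C)C(C)(C)C)[C@@H]2O[Si](C)(C)C(C)(C)C
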